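**Retrosynthetic overview**

1. Locants follow the elemane skeleton: ring C5–C10; C10 carries CH3 and the C1=C2 vinyl group; C5 carries the C4(=C3)–C15HO unit; C7 and C8 carry the lactone C11(=C13)–C12(=O)–O8. α is the ring face of the C10 methyl group, β that of the C10 vinyl group. The target comes from hydroxy lactone 20 by C9 methacryloylation and C15 acetal hydrolysis.
2. Key disconnection is the lactone bond O–C8. The enabling feature is the anti pair O8 (β, inside the cis-fused five-membered lactone on C7–C8) and O9 (α) on the adjacent ring carbons C8–C9. This is the retron of an α C8–C9 epoxide opened at C8 by the C12 carboxyl group on the β side chain at C7; the acid is unmasked from the C12 aldehyde in the same operation (18 → 20).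
3. The epoxide comes from C6–OH-directed epoxidation of the C8=C9 alkene (16). The alkene comes from C9 ketone 11 (enol triflate, formate reduction); the C12 oxidation level comes from the isopropenyl methyl group.
4. Ketone 11 comes from 4-hydroxy enone 5: the C5 side chain by alkoxide-directed 1,4-addition cis to O6, the quaternary C10 by enolate vinylation trans to the C5 substituent.
5. Enone 5 comes from (S)-carvone (carvone C5 → C7, C6 → C6, C1 → C5, C2 → C10, C3 → C9) by Shapiro diene formation, singlet-oxygen endoperoxide and Kornblum–DeLaMare opening. Ring order: carbocycle from the chiral pool; temporary endoperoxide (step 3) and epoxide (step 12); lactone ring last (step 14).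

Key step: step 14

Remark: (S)-(+)-carvone and 2-ethenyl-1,3-dioxolane are taken as commercial. The "acetal side chain" is 1-(1,3-dioxolan-2-yl)ethenyl. Configurations are given by the α/β convention above and by the SMILES in the compound list.

**Route**

Step 1
Reactants: 1 (S)-(+)-carvone
Product: 2 (S)-carvone 4-methylbenzenesulfonylhydrazone
Conditions: TsNHNH2, AcOH (cat.), EtOH, rt
Reagents that add atoms: 4-methylbenzenesulfonohydrazide, Cc1ccc(cc1)S(=O)(=O)NN
Why: Condensation of the ketone with the sulfonyl hydrazide gives the hydrazone needed for the Shapiro reaction and leaves the only stereocentre (the future C7) untouched.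

Step 2
Reactants: 2 (S)-carvone 4-methylbenzenesulfonylhydrazone
Product: 3 (5S)-2-methyl-5-(prop-1-en-2-yl)cyclohexa-1,3-diene
Conditions: MeLi (2.2 equiv), Et2O, 0 °C to rt; then H2O
Reagents that add atoms: none
Why: Shapiro reaction, in which deprotonation at N–H and at the α′ CH2, loss of sulfinate and N2 and protonation of the vinyllithium should give the conjugated ring diene (future C9=C10–C5=C6) without touching C7.

Step 3
Reactants: 3 (5S)-2-methyl-5-(prop-1-en-2-yl)cyclohexa-1,3-diene
Product: 5 (4S,5R)-4-hydroxy-2-methyl-5-(prop-1-en-2-yl)cyclohex-2-en-1-one, via endoperoxide 4 (not isolated)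
Conditions: O2, tetraphenylporphyrin (cat.), visible light, CH2Cl2, −30 °C; then Et3N, 0 °C to rt
Reagents that add atoms: dioxygen, O=O
Why: Singlet oxygen should add [4+2] to the ring diene anti to the isopropenyl group on the neighbouring sp3 carbon, so both new C–O bonds (C6 and C9) are α, and the amine should then remove the less hindered bridgehead hydrogen (C9–H, next to the CH2) in a Kornblum–DeLaMare rearrangement that breaks the weak O–O bond and gives the C9 ketone and the C6 carbinol trans to the isopropenyl group.

Step 4
Reactants: 6 2-ethenyl-1,3-dioxolane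
Product: 8 2-(1-bromoethenyl)-1,3-dioxolane, via dibromide 7 (not isolated)
Conditions: Br2, CH2Cl2, −20 °C; then t-BuOK, THF, 0 °C
Reagents that add atoms: bromine, BrBr
Why: Bromine addition to the vinyl group and base-induced loss of HBr from the carbon next to the acetal should give the 2-bromoacrolein acetal, a standard precursor of an α-acrolein anion equivalent.

Step 5
Reactants: 5 (4S,5R)-4-hydroxy-2-methyl-5-(prop-1-en-2-yl)cyclohex-2-en-1-one; 8 2-(1-bromoethenyl)-1,3-dioxolane
Product: 9 bis(triethylsilyl) compound (C9=C10 triethylsilyl enol ether; 5α-acetal side chain; 6α-OSiEt3; 7β-isopropenyl)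
Conditions: 8 (3 equiv), Mg, LiCl, THF, 0 °C; then 5, THF, −78 to −20 °C; then Et3SiCl, Et3N, DMPU, −78 °C to rt
Reagents that add atoms: chlorotriethylsilane, CC[Si](Cl)(CC)CC
Why: Alkoxide-directed conjugate addition of a Grignard reagent to a 4-oxido enone (ligand-assisted nucleophilic addition), in which the magnesium alkoxide at C6 should deliver the alkenyl group to C5 on its own α face, which is also the face trans to the C7 isopropenyl group, and the regiodefined enolate is trapped as its silyl enol ether while O6 is silylated.

Step 6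
Reactants: 9 bis(triethylsilyl) compound
Product: 11 C9 ketone with quaternary C10 (10β-ethenyl; 10α-methyl; 5α-acetal side chain; 6α-OSiEt3; 7β-isopropenyl), via sulfoxide adduct 10 (not isolated)
Conditions: MeLi, THF, 0 °C to rt; phenyl vinyl sulfoxide, −78 to −20 °C; aq. work-up; then xylenes, 135 °C
Reagents that add atoms: phenyl vinyl sulfoxide, C=CS(=O)c1ccccc1
Why: MeLi cleaves the enol ether to the regiodefined lithium enolate, which should add to phenyl vinyl sulfoxide (a vinyl cation equivalent) anti to the C5 substituent so that the new two-carbon chain on C10 is β and the methyl α, and thermal syn-elimination of benzenesulfenic acid then gives the vinyl group.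

Step 7
Reactants: 11 C9 ketone
Product: 12 C8=C9 enol triflate of 11
Conditions: KN(SiMe3)2, THF, −78 °C; PhNTf2, −78 to 0 °C
Reagents that add atoms: N-phenylbis(trifluoromethanesulfonimide), O=S(=O)(N(c1ccccc1)S(=O)(=O)C(F)(F)F)C(F)(F)F
Why: The ketone can enolise only towards C8 because C10 is quaternary, so deprotonation and O-sulfonylation should give a single enol triflate.

Step 8
Reactants: 12 enol triflate
Product: 13 allylic alcohol (7β side chain now 3-hydroxyprop-1-en-2-yl; C12–OH)
Conditions: SeO2 (cat.), t-BuOOH, CH2Cl2, 0 °C to rt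
Reagents that add atoms: tert-butyl hydroperoxide, CC(C)(C)OO (terminal oxygen source; SeO2 is the catalytic carrier)
Why: Catalytic SeO2 allylic oxidation (ene reaction, then [2,3]-shift) should take place at the methyl group of the electron-rich isopropenyl alkene, since the vinyl group has no allylic hydrogen and the enol triflate and the acetal-bearing alkene are electron-poor.

Step 9
Reactants: 13 allylic alcohol
Product: 14 cyclohexene (C8=C9 alkene with H on C9; 6α-OSiEt3; C12–OH)
Conditions: Pd(OAc)2 (cat.), PPh3, HCO2H, n-Bu3N, DMF, 60 °C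
Reagents that add atoms: none
Why: Formate reduction of the enol triflate by zerovalent palladium formed in situ (oxidative addition, formate exchange, loss of CO2, C–H reductive elimination) should replace the C9 oxygen by hydrogen and leave the C8=C9 alkene in place.

Step 10
Reactants: 14 cyclohexene
Product: 15 diol (6α-OH and C12–OH)
Conditions: Bu4NF, THF, 0 °C to rt
Reagents that add atoms: none
Why: Fluoride cleaves the triethylsilyl ether and frees the C6 hydroxyl that must direct the epoxidation.

Step 11
Reactants: 15 diol
Product: 16 hydroxy enal (7β-(3-oxoprop-1-en-2-yl); 6α-OH)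
Conditions: MnO2, CH2Cl2, rt
Reagents that add atoms: none
Why: MnO2 should oxidise only the allylic primary alcohol at C12 to the 2-substituted acrolein and leave the secondary non-allylic C6 hydroxyl alone.

Step 12
Reactants: 16 hydroxy enal
Product: 17 epoxy alcohol (8α,9α-epoxide; 6α-OH)
Conditions: VO(acac)2 (cat.), t-BuOOH, CH2Cl2, 0 °C to rt
Reagents that add atoms: tert-butyl hydroperoxide, CC(C)(C)OO
Why: Vanadium-catalysed epoxidation directed by the homoallylic C6 hydroxyl should deliver oxygen to C8=C9 on the α face (cis to O6), while the enal alkene and the acetal-substituted alkene are electron-poor and the vinyl group is too remote.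

Step 13
Reactants: 17 epoxy alcohol
Product: 18 epoxy angelate (6α-O-angeloyl; 8α,9α-epoxide; C12 aldehyde)
Conditions: angelic acid, 2,4,6-trichlorobenzoyl chloride, Et3N, toluene, rt; then 17, 75 °C
Reagents that add atoms: angelic acid, C/C=C(/C)C(=O)O
Why: Yamaguchi-type acylation through the mixed anhydride is an established way to make angelates of hindered secondary alcohols without Z-to-E isomerisation, and no stereocentre is touched.

Step 14
Reactants: 18 epoxy angelate
Product: 20 hydroxy lactone (12,8β-olide; 9α-OH; 6α-O-angeloyl; C15 dioxolane), via epoxy acid 19 (not isolated)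
Conditions: NaClO2, NaH2PO4, 2-methylbut-2-ene, t-BuOH/H2O, 0 °C to rt; then PPTS (cat.), CH2Cl2, rt
Reagents that add atoms: sodium chlorite, [Na+].[O-]Cl=O
Why: Chlorous acid adds to the C12 aldehyde and fragments to the acrylic acid 19 (Pinnick oxidation, HOCl trapped by the alkene scavenger), and the carboxyl oxygen then attacks C8 from the β face, anti to the C8–O bond of the acid-activated α-epoxide, in an intramolecular SN2 opening with inversion at C8. The closest known reaction type is the acid-promoted cyclisation of trans-2,3-epoxycyclohexylacetic acids to cis-fused hydroxy γ-lactones, the epoxide counterpart of iodolactonisation. The lactone ring closes in the 5-exo-tet mode, the breaking C8–O bond lying outside the new ring. C8 is controlled by the tether, because the carboxyl group sits on the β substituent at C7 and can reach C8 only from the β face, so the lactone is cis-fused; C9 keeps the α oxygen delivered in step 12 and therefore ends trans to O8. The step needs C8-over-C9 regioselectivity and the absence of a competing nucleophile: attack at C9 would be a 6-endo opening at a neopentyl carbon next to quaternary C10, and the C6 oxygen is already acylated, so no 6,12-lactone can form. The acetal, the angelate and the remaining alkenes should be inert to buffered NaClO2 in the presence of the scavenger.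

Step 15
Reactants: 20 hydroxy lactone
Product: 21 methacrylate (9α-O-methacryloyl; C15 dioxolane)
Conditions: methacrylic anhydride, Et3N, DMAP (cat.), CH2Cl2, rt
Reagents that add atoms: methacrylic anhydride, CC(=C)C(=O)OC(=O)C(C)=C
Why: DMAP-catalysed acylation of the only free hydroxyl (C9) should give the methacrylate with retention at C9.

Step 16
Reactants: 21 methacrylate
Product: 22 CNP0102441.1
Conditions: TsOH·H2O (cat.), acetone/H2O, rt
Reagents that add atoms: water, O
Why: Mild aqueous acid hydrolyses the dioxolane to the conjugated C15 aldehyde, while the lactone and the two esters should be stable and no stereocentre is touched.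

**Compound list**

1 | (S)-(+)-carvone, (5S)-2-methyl-5-(prop-1-en-2-yl)cyclohex-2-en-1-one | CC1=CC[C@@H](CC1=O)C(C)=C | starting material
2 | (S)-carvone 4-methylbenzenesulfonylhydrazone | CC1=CC[C@@H](CC1=NNS(=O)(=O)c2ccc(C)cc2)C(C)=C | intermediate
3 | (5S)-2-methyl-5-(prop-1-en-2-yl)cyclohexa-1,3-diene | CC1=CC[C@@H](C=C1)C(C)=C | intermediate
4 | 5-methyl-7-(prop-1-en-2-yl)-2,3-dioxabicyclo[2.2.2]oct-5-ene, isopropenyl anti to the O–O bridge | CC1=C[C@@H]2OO[C@H]1C[C@@H]2C(C)=C | intermediate
5 | (4S,5R)-4-hydroxy-2-methyl-5-(prop-1-en-2-yl)cyclohex-2-en-1-one (hydroxyl trans to isopropenyl) | CC1=C[C@H](O)[C@@H](C(C)=C)CC1=O | intermediate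
6 | 2-ethenyl-1,3-dioxolane | C=CC1OCCO1 | starting material
7 | 2-(1,2-dibromoethyl)-1,3-dioxolane (racemic) | BrCC(Br)C1OCCO1 | intermediate
8 | 2-(1-bromoethenyl)-1,3-dioxolane | C=C(Br)C1OCCO1 | intermediate
9 | bis(triethylsilyl) compound: C9(OSiEt3)=C10(CH3) enol ether, 5α-acetal side chain, 6α-OSiEt3, 7β-isopropenyl | C=C(C2OCCO2)[C@@H]1[C@H](O[Si](CC)(CC)CC)[C@@H](C(C)=C)CC(O[Si](CC)(CC)CC)=C1C | intermediate
10 | sulfoxide adduct: C9 ketone, C10 with α-methyl and β-[2-(phenylsulfinyl)ethyl] (mixture at sulfur), otherwise as 11 | O=S(CC[C@@]1(C)[C@H](C(=C)C2OCCO2)[C@H](O[Si](CC)(CC)CC)[C@@H](C(C)=C)CC1=O)c1ccccc1 | intermediate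
11 | C9 ketone: C10 with α-methyl and β-ethenyl, 5α-acetal side chain, 6α-OSiEt3, 7β-isopropenyl | C=C[C@@]1(C)[C@H](C(=C)C2OCCO2)[C@H](O[Si](CC)(CC)CC)[C@@H](C(C)=C)CC1=O | intermediate
12 | C8=C9 enol triflate of 11 | C=C[C@@]1(C)[C@H](C(=C)C2OCCO2)[C@H](O[Si](CC)(CC)CC)[C@@H](C(C)=C)C=C1OS(=O)(=O)C(F)(F)F | intermediate
13 | allylic alcohol: 12 with the 7β side chain as 3-hydroxyprop-1-en-2-yl | C=C[C@@]1(C)[C@H](C(=C)C2OCCO2)[C@H](O[Si](CC)(CC)CC)[C@@H](C(=C)CO)C=C1OS(=O)(=O)C(F)(F)F | intermediate
14 | cyclohexene: C8=C9 alkene, 6α-OSiEt3, C12–OH | C=C[C@@]1(C)[C@H](C(=C)C2OCCO2)[C@H](O[Si](CC)(CC)CC)[C@@H](C(=C)CO)C=C1 | intermediate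
15 | diol: 6α-OH and C12–OH, C8=C9 alkene | C=C[C@@]1(C)[C@H](C(=C)C2OCCO2)[C@H](O)[C@@H](C(=C)CO)C=C1 | intermediate
16 | hydroxy enal: 6α-OH, 7β-(3-oxoprop-1-en-2-yl), C8=C9 alkene | C=C[C@@]1(C)[C@H](C(=C)C2OCCO2)[C@H](O)[C@@H](C(=C)C=O)C=C1 | intermediate
17 | epoxy alcohol: 8α,9α-epoxide of 16 | C=C[C@@]1(C)[C@H](C(=C)C3OCCO3)[C@H](O)[C@@H](C(=C)C=O)[C@@H]2O[C@@H]21 | intermediate
18 | epoxy angelate: 6α-O-[(Z)-2-methylbut-2-enoyl] derivative of 17 | C=C[C@@]1(C)[C@H](C(=C)C3OCCO3)[C@H](OC(=O)/C(C)=C\C)[C@@H](C(=C)C=O)[C@@H]2O[C@@H]21 | intermediate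
19 | epoxy acid: 18 with C12 as carboxylic acid | C=C[C@@]1(C)[C@H](C(=C)C3OCCO3)[C@H](OC(=O)/C(C)=C\C)[C@@H](C(=C)C(=O)O)[C@@H]2O[C@@H]21 | intermediate
20 | hydroxy lactone: cis-fused 12,8β-olide with 11(13)-methylene, 9α-OH, 6α-O-angeloyl, C15 dioxolane | C=C[C@@]1(C)[C@H](C(=C)C3OCCO3)[C@H](OC(=O)/C(C)=C\C)[C@H]2C(=C)C(=O)O[C@H]2[C@@H]1O | intermediate
21 | methacrylate: 9α-O-(2-methylprop-2-enoyl) derivative of 20 | C=C[C@@]1(C)[C@H](C(=C)C3OCCO3)[C@H](OC(=O)/C(C)=C\C)[C@H]2C(=C)C(=O)O[C@H]2[C@@H]1OC(=O)C(=C)C | intermediate
22 | CNP0102441.1: 6α-angeloyloxy-9α-methacryloyloxy-15-oxoelema-1,3,11(13)-trien-12,8β-olide | C=C[C@@]1(C)[C@H](C(=C)C=O)[C@H](OC(=O)/C(C)=C\C)[C@H]2C(=C)C(=O)O[C@H]2[C@@H]1OC(=O)C(=C)C | target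

**Step count and risks**

Total step count: 16. Longest linear sequence: 15 steps (steps 1–3 and 5–16, from 1).

Steps most likely to fail:

Step 3. The risk is poor facial selectivity in the singlet-oxygen cycloaddition (one allylic substituent is the only control element) and removal of the wrong bridgehead hydrogen in the base-induced opening, which would give the regioisomeric hydroxy enone. The fallback sets out from 1 and comes back at 5. The kinetic lithium enolate of 1 (LDA, THF, −78 °C) is oxidised at the α′ carbon with 2-(phenylsulfonyl)-3-phenyloxaziridine, anti to the neighbouring isopropenyl group, to give trans-6-hydroxycarvone F1. Silylation (t-BuMe2SiCl, imidazole, DMF) gives the silyl ether F2. Nucleophilic epoxidation (H2O2, NaOH, MeOH, 0 °C) gives the epoxy ketone F3. Wharton transposition (N2H4·H2O, AcOH, MeOH) gives the transposed allylic alcohol F4. Oxidation with Dess–Martin periodinane gives the transposed silyloxy enone F5, and Bu4NF then gives 5.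

Step 5. The risk is 1,2-addition to the carbonyl group, delivery to the β face if the magnesium alkoxide does not hold the reagent, and β-elimination of the β-alkoxy alkenylmagnesium reagent on warming. The fallback sets out from 5 and comes back at 9. Enone 5 is silylated (Et3SiCl, imidazole, DMF) to the triethylsilyl ether F6. The alkenyl group is then added under copper catalysis (Grignard reagent from 8, CuBr·SMe2 (cat.), Et3SiCl, THF, −78 °C). The organocopper secures the 1,4-regiochemistry, axial attack trans to the C7 isopropenyl group should set the face, and trapping of the enolate gives 9 directly.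

Step 6. The risk is sluggish conjugate addition of the hindered tetrasubstituted enolate to the vinyl sulfoxide, with proton transfer returning the C10–H ketone. The fallback sets out from 9 and comes back at 11. The lithium enolate from 9 (MeLi, THF) is trapped with acetaldehyde at −78 °C, again anti to the C5 substituent, to give the aldol adduct F7 (mixture at the carbinol carbon). Dehydration with Martin sulfurane (Ph2S[OC(CF3)2Ph]2, CH2Cl2, rt) then gives 11.

Further compounds
F1 | step 3 | trans-6-hydroxycarvone (hydroxyl on the α′ carbon, trans to isopropenyl) | CC1=CC[C@H](C(C)=C)[C@@H](O)C1=O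
F2 | step 3 | tert-butyldimethylsilyl ether of F1 | CC1=CC[C@H](C(C)=C)[C@@H](O[Si](C)(C)C(C)(C)C)C1=O
F3 | step 3 | 2,3-epoxy ketone of F2 (epoxide trans to isopropenyl) | C[C@]12O[C@H]1C[C@H](C(C)=C)[C@@H](O[Si](C)(C)C(C)(C)C)C2=O
F4 | step 3 | transposed allylic alcohol (C9–OH, C10=C5 alkene, 6α-OSiMe2t-Bu) | CC1=C[C@H](O[Si](C)(C)C(C)(C)C)[C@@H](C(C)=C)C[C@@H]1O
F5 | step 3 | tert-butyldimethylsilyl ether of 5 | CC1=C[C@H](O[Si](C)(C)C(C)(C)C)[C@@H](C(C)=C)CC1=O
F6 | step 5 | triethylsilyl ether of 5 | CC1=C[C@H](O[Si](CC)(CC)CC)[C@@H](C(C)=C)CC1=O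
F7 | step 6 | aldol adduct: 11 with 1-hydroxyethyl in place of ethenyl on C10 (mixture at the carbinol carbon) | CC(O)[C@@]1(C)[C@H](C(=C)C2OCCO2)[C@H](O[Si](CC)(CC)CC)[C@@H](C(C)=C)CC1=O
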